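The target is an acyclic 3-hydroxy-3-methylglutarate whose C3 carbinol is stereogenic only because the C1 and C5 carboxyls differ; the aryl ring is a spectator. C3 is therefore taken from (R)-citramalic acid, one carbon short on one arm. A single Arndt–Eistert operation lengthens that arm and esterifies it. The diazoketone made at the carboxyl next to the carbinol (tertiary oxygen as triethylsilyl ether, distal carboxyl as 2,2,2-trichloroethyl ester) undergoes silver-promoted Wolff rearrangement, the carbinol carbon migrating with retention to form C2–C3. The ketene is captured by phenol-silylated (Z)-sinapyl alcohol to form the ester C–O bond. No ring closes. Buffered fluoride, then buffered zinc, release the target without a free phenoxide.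

Key step: step 9

Remarks on the chemistry (assumptions and design choices)
- Configuration: traced atom by atom, (R)-citramalic acid leads to the (R)-target. The carbinol is never touched; its descriptor reads S in the two diesters after the key step only because the trichloroethyl arm outranks the allyl arm.
- Distal ester: a 2,2,2-trichloroethyl ester is used because zinc at pH 4–5 removes it without ever generating a phenoxide. A 2-silylethyl ester would need unbuffered fluoride, under which a 4-oxidocinnamyl ester can expel its carboxylate through a quinone methide.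
- Carbon ester, not silyl ester or free acid: this keeps the ketene from being captured internally as the achiral cyclic glutaric anhydride, which would erase the stereochemical information.
- Acid activation: the hindered α-silyloxy acid is activated as its acid chloride under neutral conditions, since a mixed anhydride could be attacked at the wrong carbonyl.
- Purchased materials: (R)-citramalic acid, 2,2,2-trichloroethanol, trimethylsilyldiazomethane, syringaldehyde and methyl bis(2,2,2-trifluoroethyl)phosphonoacetate are assumed to be commercial.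
- Handling: all Z-configured compounds are handled with exclusion of light.

Step 1
Reactants: 1 (R)-citramalic acid
Product: 2 2-[(4R)-2,2,4-trimethyl-5-oxo-1,3-dioxolan-4-yl]acetic acid
Conditions: Me2C(OMe)2, TsOH·H2O (cat.), rt
Reagents that add atoms: 2,2-dimethoxypropane, COC(C)(C)OC
Why: Acid-catalysed transketalisation (acetonide formation of an α-hydroxy acid) ties the carboxyl next to the carbinol and the tertiary hydroxyl into the favoured five-membered dioxolanone, leaving only the distal CH2CO2H free; the quaternary stereocentre cannot epimerise.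

Step 2
Reactants: 2 2-[(4R)-2,2,4-trimethyl-5-oxo-1,3-dioxolan-4-yl]acetic acid; 3 2,2,2-trichloroethanol
Product: 4 2,2,2-trichloroethyl 2-[(4R)-2,2,4-trimethyl-5-oxo-1,3-dioxolan-4-yl]acetate
Conditions: DCC, DMAP (cat.), CH2Cl2, 0 °C to rt
Reagents that add atoms: none
Why: Steglich esterification of the one free, unhindered carboxyl is routine, and the dioxolanone is inert to carbodiimide and DMAP.

Step 3
Reactants: 4 2,2,2-trichloroethyl 2-[(4R)-2,2,4-trimethyl-5-oxo-1,3-dioxolan-4-yl]acetate
Product: 5 (2R)-2-hydroxy-2-methyl-4-oxo-4-(2,2,2-trichloroethoxy)butanoic acid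
Conditions: AcOH/H2O/THF (3:1:1), 45 °C
Reagents that add atoms: none
Why: Mild aqueous acid cleaves the dioxolanone at its ketal carbon (acetonide hydrolysis, the water oxygen leaving in acetone) far faster than it touches the trichloroethyl ester, so the α-hydroxy acid is released with the distal arm still blocked.

Step 4
Reactants: 5 (2R)-2-hydroxy-2-methyl-4-oxo-4-(2,2,2-trichloroethoxy)butanoic acid
Product: 7 (2R)-2-methyl-4-oxo-4-(2,2,2-trichloroethoxy)-2-(triethylsilyloxy)butanoic acid, via silyl ester 6 (not isolated)
Conditions: Et3SiOTf (2.3 equiv), 2,6-lutidine (3 equiv), CH2Cl2, −78 to 0 °C; then THF/aq. citric acid (pH 4), 0 °C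
Reagents that add atoms: triethylsilyl trifluoromethanesulfonate, CC[Si](CC)(CC)OS(=O)(=O)C(F)(F)F
Why: The silyl triflate with a hindered pyridine base silylates both the tertiary hydroxyl and the carboxyl (silyl ether formation), and only the far more labile silyl ester is hydrolysed in the mildly acidic aqueous work-up.

Step 5
Reactants: 7 (2R)-2-methyl-4-oxo-4-(2,2,2-trichloroethoxy)-2-(triethylsilyloxy)butanoic acid; 8 trimethylsilyldiazomethane
Product: 11 2,2,2-trichloroethyl (3R)-5-diazo-3-methyl-4-oxo-3-(triethylsilyloxy)pentanoate, via acid chloride 9 (not isolated), via C-silyl diazoketone 10 (not isolated)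
Conditions: 1-chloro-N,N,2-trimethylprop-1-en-1-amine, CH2Cl2, 0 °C to rt; then Me3SiCHN2 (1.5 equiv), Et3N (1.5 equiv), THF/MeCN, 0 °C to rt; aq. NaHCO3 work-up
Reagents that add atoms: none
Why: The neutral α-chloroenamine converts the hindered, non-enolisable acid into its acid chloride without acid that would endanger the silyl ether, and C-acylation of the diazoalkane followed by protodesilylation on work-up gives the α-diazoketone (first stage of an Arndt–Eistert sequence).

Step 6
Reactants: 12 syringaldehyde
Product: 13 3,5-dimethoxy-4-(triisopropylsilyloxy)benzaldehyde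
Conditions: i-Pr3SiCl, imidazole, DMF, rt
Reagents that add atoms: triisopropylsilyl chloride, CC(C)[Si](Cl)(C(C)C)C(C)C
Why: Imidazole-mediated silylation of the acidic phenol (silyl ether formation) masks the only other hydroxyl of the alcohol partner, and the bulky group withstands amide base, hydride and amine.

Step 7
Reactants: 13 3,5-dimethoxy-4-(triisopropylsilyloxy)benzaldehyde; 14 methyl 2-[bis(2,2,2-trifluoroethoxy)phosphoryl]acetate
Product: 15 methyl (2Z)-3-[3,5-dimethoxy-4-(triisopropylsilyloxy)phenyl]prop-2-enoate
Conditions: KN(SiMe3)2, 18-crown-6, THF, −78 °C, dark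
Reagents that add atoms: none
Why: In the Still–Gennari variant of the Horner–Wadsworth–Emmons olefination the electron-poor trifluoroethyl phosphonate and the dissociated potassium counter-ion make elimination from the kinetic adduct fast, which should give mainly the Z-cinnamate.

Step 8
Reactants: 15 methyl (2Z)-3-[3,5-dimethoxy-4-(triisopropylsilyloxy)phenyl]prop-2-enoate
Product: 16 (2Z)-3-[3,5-dimethoxy-4-(triisopropylsilyloxy)phenyl]prop-2-en-1-ol
Conditions: i-Bu2AlH, CH2Cl2, −78 °C; aq. KNaC4H4O6 work-up, dark
Reagents that add atoms: none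
Why: 1,2-Reduction of the ester by the aluminium hydride at low temperature (ester-to-alcohol reduction) leaves the Z-alkene and the aryl silyl ether untouched.

Step 9
Reactants: 11 2,2,2-trichloroethyl (3R)-5-diazo-3-methyl-4-oxo-3-(triethylsilyloxy)pentanoate; 16 (2Z)-3-[3,5-dimethoxy-4-(triisopropylsilyloxy)phenyl]prop-2-en-1-ol
Product: 18 1-{(2Z)-3-[3,5-dimethoxy-4-(triisopropylsilyloxy)phenyl]prop-2-en-1-yl} 5-(2,2,2-trichloroethyl) (3S)-3-methyl-3-(triethylsilyloxy)pentanedioate, via ketene 17 (not isolated)
Conditions: AgO2CPh (0.15 equiv), Et3N (3 equiv), THF, −25 °C to rt, dark, anhydrous; 11 in slight excess over 16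
Reagents that add atoms: none
Why: Monovalent silver (AgO2CPh activated by Et3N) promotes loss of N2 from 11, and the bond from the carbinol carbon to the acyl carbon shifts in a concerted 1,2-migration to the former diazo carbon, which creates the C2–C3 bond of the target numbering and ketene 17. The primary allylic hydroxyl of 16 then adds to the ketene carbon and the enol tautomerises, which creates the ester C–O bond; the closest known reaction type is the Arndt–Eistert homologation, a silver-catalysed Wolff rearrangement with alcohol capture of the ketene. No ring closes and no stereocentre is created: the existing quaternary carbinol migrates with retention, so its spatial arrangement is that of 1, and the descriptor becomes S only because the trichloroethyl arm now outranks the allyl arm. The step needs capture by a single hydroxyl, which is secured because the phenol and the tertiary carbinol are silylated and the distal carboxyl is a carbon ester, so neither a β-lactone nor the achiral cyclic anhydride can form. It also needs the Z-alkene and the electron-rich allylic C–O bond to survive, which the dark, neutral, non-ionising conditions should ensure.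

Step 10
Reactants: 18 1-{(2Z)-3-[3,5-dimethoxy-4-(triisopropylsilyloxy)phenyl]prop-2-en-1-yl} 5-(2,2,2-trichloroethyl) (3S)-3-methyl-3-(triethylsilyloxy)pentanedioate
Product: 19 1-[(2Z)-3-(4-hydroxy-3,5-dimethoxyphenyl)prop-2-en-1-yl] 5-(2,2,2-trichloroethyl) (3S)-3-hydroxy-3-methylpentanedioate
Conditions: Bu4NF/AcOH (1:1.2), THF, 0 °C to rt, dark
Reagents that add atoms: none
Why: Fluoride buffered with acetic acid cleaves the aryl and the tertiary silyl ethers (fluoride desilylation) while the phenol stays protonated, so the 4-hydroxycinnamyl ester cannot expel its carboxylate through a quinone methide, and the trichloroethyl ester is inert.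

Step 11
Reactants: 19 1-[(2Z)-3-(4-hydroxy-3,5-dimethoxyphenyl)prop-2-en-1-yl] 5-(2,2,2-trichloroethyl) (3S)-3-hydroxy-3-methylpentanedioate
Product: 20 (3R)-3-hydroxy-5-{[(2Z)-3-(4-hydroxy-3,5-dimethoxyphenyl)prop-2-en-1-yl]oxy}-3-methyl-5-oxopentanoic acid
Conditions: Zn dust, THF/1 M aq. KH2PO4, rt, dark
Reagents that add atoms: none
Why: Zinc inserts into a C–Cl bond of the trichloroethyl group and the organozinc fragments to the carboxylate and 1,1-dichloroethene (reductive β-elimination) at pH 4–5, which should leave the Z-allylic ester, the free phenol and the tertiary carbinol alone and cannot exchange the two arms.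

Compound list
1 | (R)-citramalic acid, (2R)-2-hydroxy-2-methylbutanedioic acid | OC(=O)[C@](C)(O)CC(=O)O | starting material
2 | 2-[(4R)-2,2,4-trimethyl-5-oxo-1,3-dioxolan-4-yl]acetic acid | CC1(C)OC(=O)[C@](C)(O1)CC(=O)O | intermediate
3 | 2,2,2-trichloroethanol | OCC(Cl)(Cl)Cl | starting material
4 | 2,2,2-trichloroethyl 2-[(4R)-2,2,4-trimethyl-5-oxo-1,3-dioxolan-4-yl]acetate | CC1(C)OC(=O)[C@](C)(O1)CC(=O)OCC(Cl)(Cl)Cl | intermediate
5 | (2R)-2-hydroxy-2-methyl-4-oxo-4-(2,2,2-trichloroethoxy)butanoic acid | OC(=O)[C@](C)(O)CC(=O)OCC(Cl)(Cl)Cl | intermediate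
6 | silyl ester: 4-(2,2,2-trichloroethyl) 1-(triethylsilyl) (2R)-2-methyl-2-(triethylsilyloxy)butanedioate | CC[Si](CC)(CC)OC(=O)[C@](C)(O[Si](CC)(CC)CC)CC(=O)OCC(Cl)(Cl)Cl | intermediate
7 | (2R)-2-methyl-4-oxo-4-(2,2,2-trichloroethoxy)-2-(triethylsilyloxy)butanoic acid | OC(=O)[C@](C)(O[Si](CC)(CC)CC)CC(=O)OCC(Cl)(Cl)Cl | intermediate
8 | trimethylsilyldiazomethane | C[Si](C)(C)C=[N+]=[N-] | starting material
9 | acid chloride: 2,2,2-trichloroethyl (3R)-4-chloro-3-methyl-4-oxo-3-(triethylsilyloxy)butanoate | ClC(=O)[C@](C)(O[Si](CC)(CC)CC)CC(=O)OCC(Cl)(Cl)Cl | intermediate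
10 | C-silyl diazoketone: 2,2,2-trichloroethyl (3R)-5-diazo-3-methyl-4-oxo-3-(triethylsilyloxy)-5-(trimethylsilyl)pentanoate | C[Si](C)(C)C(=[N+]=[N-])C(=O)[C@](C)(O[Si](CC)(CC)CC)CC(=O)OCC(Cl)(Cl)Cl | intermediate
11 | 2,2,2-trichloroethyl (3R)-5-diazo-3-methyl-4-oxo-3-(triethylsilyloxy)pentanoate | [N-]=[N+]=CC(=O)[C@](C)(O[Si](CC)(CC)CC)CC(=O)OCC(Cl)(Cl)Cl | intermediate
12 | syringaldehyde, 4-hydroxy-3,5-dimethoxybenzaldehyde | COc1cc(C=O)cc(OC)c1O | starting material
13 | 3,5-dimethoxy-4-(triisopropylsilyloxy)benzaldehyde | COc1cc(C=O)cc(OC)c1O[Si](C(C)C)(C(C)C)C(C)C | intermediate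
14 | methyl 2-[bis(2,2,2-trifluoroethoxy)phosphoryl]acetate | COC(=O)CP(=O)(OCC(F)(F)F)OCC(F)(F)F | starting material
15 | methyl (2Z)-3-[3,5-dimethoxy-4-(triisopropylsilyloxy)phenyl]prop-2-enoate | COC(=O)/C=C\c1cc(OC)c(O[Si](C(C)C)(C(C)C)C(C)C)c(OC)c1 | intermediate
16 | (2Z)-3-[3,5-dimethoxy-4-(triisopropylsilyloxy)phenyl]prop-2-en-1-ol | COc1cc(/C=C\CO)cc(OC)c1O[Si](C(C)C)(C(C)C)C(C)C | intermediate
17 | ketene: 2,2,2-trichloroethyl (3R)-3-methyl-5-oxo-3-(triethylsilyloxy)pent-4-enoate | O=C=C[C@](C)(O[Si](CC)(CC)CC)CC(=O)OCC(Cl)(Cl)Cl | intermediate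
18 | 1-{(2Z)-3-[3,5-dimethoxy-4-(triisopropylsilyloxy)phenyl]prop-2-en-1-yl} 5-(2,2,2-trichloroethyl) (3S)-3-methyl-3-(triethylsilyloxy)pentanedioate | COc1cc(/C=C\COC(=O)C[C@](C)(O[Si](CC)(CC)CC)CC(=O)OCC(Cl)(Cl)Cl)cc(OC)c1O[Si](C(C)C)(C(C)C)C(C)C | intermediate
19 | 1-[(2Z)-3-(4-hydroxy-3,5-dimethoxyphenyl)prop-2-en-1-yl] 5-(2,2,2-trichloroethyl) (3S)-3-hydroxy-3-methylpentanedioate | COc1cc(/C=C\COC(=O)C[C@](C)(O)CC(=O)OCC(Cl)(Cl)Cl)cc(OC)c1O | intermediate
20 | (3R)-3-hydroxy-5-{[(2Z)-3-(4-hydroxy-3,5-dimethoxyphenyl)prop-2-en-1-yl]oxy}-3-methyl-5-oxopentanoic acid | COc1cc(/C=C\COC(=O)C[C@](C)(O)CC(=O)O)cc(OC)c1O | target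

Total step count: 11.
Longest linear sequence: 8 steps (steps 1–5, 9, 10, 11); steps 6–8 form the second branch.

Steps most likely to fail

Step 9. The migrating carbon is fully substituted and oxygen-bearing, so the silver-promoted rearrangement may be slow. Carbene side reactions (O–H insertion into the alcohol, reduction) or ketene self-condensation could then outrun capture by a stoichiometric alcohol. The fallback sets out from 11 and comes back at 18, and separates rearrangement from ester formation. Because 11 carries no alkene, it can be irradiated (365 nm, THF/H2O, 0 °C); the photochemical Wolff rearrangement is less sensitive to the bulk of the migrating group. Water adds to ketene 17 to give (3S)-3-methyl-5-oxo-5-(2,2,2-trichloroethoxy)-3-(triethylsilyloxy)pentanoic acid F1. Steglich esterification of this acid with 16 (DCC, DMAP (cat.), CH2Cl2, 0 °C, dark) should then give 18 under neutral conditions.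

Step 5. C-acylation of the diazoalkane by the neopentyl-type acid chloride may be sluggish, so that hydrolysis back to the acid or loss of the silyl ether intervenes. The fallback sets out from acid chloride 9 and comes back at 11, and replaces acylation of a diazoalkane by diazo transfer. Coupling of 9 with Me2Zn under Pd(PPh3)4 catalysis (THF, 0 °C, Negishi-type acylation) should give the methyl ketone 2,2,2-trichloroethyl (3R)-3-methyl-4-oxo-3-(triethylsilyloxy)pentanoate F2. Its kinetic enolate (LiN(SiMe3)2, THF, −78 °C) is trifluoroacetylated with CF3CO2CH2CF3 to 2,2,2-trichloroethyl (3R)-7,7,7-trifluoro-3-methyl-4,6-dioxo-3-(triethylsilyloxy)heptanoate F3. MeSO2N3 with Et3N and H2O in MeCN then effects detrifluoroacetylative diazo transfer to 11.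

Step 7. Z-selectivity of the olefination may be incomplete, and the Z-cinnamate may isomerise to E under light or base. The fallback sets out from 13 and comes back at 16, bypassing 15, and fixes the geometry by syn addition of hydrogen to an alkyne. A Corey–Fuchs reaction (CBr4, PPh3, CH2Cl2, 0 °C) gives [4-(2,2-dibromoethenyl)-2,6-dimethoxyphenoxy]triisopropylsilane F4. Treatment with n-BuLi (2 equiv, THF, −78 °C) and then paraformaldehyde gives 3-[3,5-dimethoxy-4-(triisopropylsilyloxy)phenyl]prop-2-yn-1-ol F5. Semi-hydrogenation (H2, Pd/CaCO3 poisoned with Pb(OAc)2, quinoline, EtOAc, rt) should then give 16.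

Further compounds
F1 | step 9 | (3S)-3-methyl-5-oxo-5-(2,2,2-trichloroethoxy)-3-(triethylsilyloxy)pentanoic acid | OC(=O)C[C@](C)(O[Si](CC)(CC)CC)CC(=O)OCC(Cl)(Cl)Cl
F2 | step 5 | 2,2,2-trichloroethyl (3R)-3-methyl-4-oxo-3-(triethylsilyloxy)pentanoate | CC(=O)[C@](C)(O[Si](CC)(CC)CC)CC(=O)OCC(Cl)(Cl)Cl
F3 | step 5 | 2,2,2-trichloroethyl (3R)-7,7,7-trifluoro-3-methyl-4,6-dioxo-3-(triethylsilyloxy)heptanoate | FC(F)(F)C(=O)CC(=O)[C@](C)(O[Si](CC)(CC)CC)CC(=O)OCC(Cl)(Cl)Cl
F4 | step 7 | [4-(2,2-dibromoethenyl)-2,6-dimethoxyphenoxy]triisopropylsilane | COc1cc(C=C(Br)Br)cc(OC)c1O[Si](C(C)C)(C(C)C)C(C)C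
F5 | step 7 | 3-[3,5-dimethoxy-4-(triisopropylsilyloxy)phenyl]prop-2-yn-1-ol | COc1cc(C#CCO)cc(OC)c1O[Si](C(C)C)(C(C)C)C(C)C
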